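(The numbers in the tables are calculated for substances that don't exist; the scatter is artificial.)

In the amber run target reached twice its 10.0 min value by 25.0 min, while the time grew 2.50 times, so the curve was already bending.

| flask | starting material | temperature | remark | time |
|---|---|---|---|---|
| amber | 2.5 M | 50 °C | run made earlier |  |
| gamma | 3.0 M | 50 °C |  | 2.0 h |
| delta | 0.60 M | 50 °C |  | 2.0 h |
| eta | 1.2 M | 50 °C |  | 2.0 h |
| alpha | 2.3 M | 50 °C |  | 2.0 h |

amber run (percent of the starting material charged)

| time / min | target / % |
|---|---|
| 3.00 | 4.4 |
| 6.00 | 7.4 |
| 10.0 | 12.5 |
| 15.0 | 17.9 |
| 20.0 | 22.0 |
| 25.0 | 25.5 |

(standard deviation of a reading: 0.3 percentage points)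

- a species is counted by the starting material in it: one target or over-reaction product counts as two
- steps that have been proposed: 2 starting material -> target; starting material <-> dormant form; target -> over-reaction product

- all flasks from highest to lowest amount of target, in percent of the starting material charged, at 2.0 h (gamma / delta / eta / alpha)
- the amount of target, in percent of the starting material charged of the flask you put first, at 2.0 h
- the amount of target, in percent of the starting material charged of the flask you put last, at 2.0 h

The target -> over-reaction product step runs one way, so the road ends in over-reaction product, with target as the kinetic product on the way. The question at 2.0 h was how far along that road each flask had come.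

I began with the main step by itself. There, the fraction of the charge turned to target, divided by the fraction left, grows in proportion to time and to the charge. I call this ratio the clock. Amber's last reading gave it a slope of 0.0137 /min. Scaling by charge, gamma's clock at 2.0 h read 1.97 and delta's read 0.394. A clock divided by one plus itself is the fraction formed, so the main step by itself allowed about 66.3 % in gamma and 28.3 % in delta. Alpha and eta lay between, in order of charge .

Next I added the loss of target to over-reaction product, which lowers each number. Amber hinted at a drain of some kind: the slope read 0.0145 /min at 15.0 min, higher than at 25.0 min, but with a scatter of 0.3 percentage points in the readings I could not name its step.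

Last came the dormant form, which parks starting material. It should lower delta's number by a larger share, because delta's clock ran slower than gamma's. I committed to the order by charge, with the clock's numbers as estimates from above.

The forecast gave gamma > alpha > eta > delta, with 53 % first and 23.5 % last, on the ground that “formation is second-order while the loss is first-order”.

The flask gave gamma > alpha > eta > delta, with gamma at 53.0 % and delta at 20.7 %.

    2 starting material → target (k = 5.10 × 10⁻⁵ /M/s, Ea = 65.0 kJ/mol)
    starting material ⇌ dormant form (K = 0.810, k = 8.30 × 10⁻⁵ /s, Ea = 93.0 kJ/mol, ΔH = −13.0 kJ/mol)
    target → over-reaction product (k = 1.10 × 10⁻⁵ /s, Ea = 102 kJ/mol)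
    (constants at 50 °C)

Gamma was not at rest at 2.0 h: target and over-reaction product together held 56.1 %, less than the clock's 66.3 %, while 26 % remained starting material and 18.2 % stood as dormant form. With gamma left until 5.0 h, the clock allowed 83.1 % against 68.5 % found, with target at 58.6 %. At ten times the time it allowed 95.2 % against 86.5 %, but target had dropped to 45.0 % and over-reaction product had climbed to 41.6 %. Delta by then had risen to 34.5 %, still below gamma's 45.0 %.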